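## The problem

Target **21** is the 7-O-alkyl ether of 7-hydroxy-8-methoxycoumarin with an oxidised geranyl chain. The chain is numbered here from C1' (the OCH2 carbon) to C7' (the terminal alkene carbon bearing two methyl groups). The bicyclic lactone can be bought, so the task is to build a ten-carbon acyclic chain and join it through the C1'–O bond.

The chain holds three stereocentres. C2' and C3' belong to a trans-trisubstituted oxirane (2'R,3'R; C3' is fully substituted and carries the methyl group). C5' (R) is a secondary allylic carbinol, one methylene away from C3'.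

C2' and C3' are adjacent and can control each other. An oxygen at C3' stands 1,3 to C5' and can direct hydride delivery to a C5' ketone. One stereocentre at C2' can therefore relay to the other two.

Three functions limit the chemistry. The epoxide opens at C3' under acid. The C5' allylic alcohol next to the C6'=C7' double bond ionises easily under acid. The coumarin is a lactone and Michael acceptor that will not survive organometallic reagents, hydride donors or hot aqueous base. The epoxide should therefore be formed late under basic conditions, the coumarin should enter late as a nucleophile, and nothing acidic should follow.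

The feature that opens the route is the oxygen pattern. C1', C2' and C3' each carry one oxygen, as the three carbons of glyceric acid do, with C3' at the oxidation level of the carboxyl carbon. C4'–C7', with its two methyl groups and the C5' oxygen, is the skeleton of mesityl oxide. The C3'–C4' bond is thus an aldol bond between the α'-carbon of mesityl oxide and a methyl ketone made from glycerate. The trans epoxide corresponds to a 2',3'-anti diol closed with one inversion at C2'.

## Retrosynthesis

**21 to 20.** The last operation is cleavage of the O–Si bond at C5' of silyl ether **20**. The allylic alcohol must be masked from the moment it exists, because it would compete in both sulfonylations and would not tolerate the acetonide hydrolysis. A tert-butyldimethylsilyl ether is chosen because buffered fluoride removes it without acid, which the epoxide of **21** requires.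

**20 to 17.** The epoxide is cut at the O–C2' bond, leading through alkoxide **19** and mesylate **18** to diol **17**. The neighbouring option, epoxidation of a C2'=C3' alkene, has no allylic hydroxyl to direct it and would compete with the C6'=C7' alkene. The cut turns the two oxirane stereocentres into two carbinols with the glycerate oxygen pattern. The forward reaction must sulfonylate the secondary C2' hydroxyl in the presence of the tertiary one, then displace with inversion at C2'. That fixes the required diol as 2',3'-anti, (2'S,3'R).

**17 to 14 and 15.** The C1'–OAr bond is cut, giving primary tosylate **14** and purchasable phenol **15**, which reacts as phenoxide **16**. Joining earlier is excluded, because the lactone would meet a Grignard reagent, a borohydride and BF3. A direct Mitsunobu etherification of triol **13** was considered and set aside. 1,2-Diols react under those conditions through cyclic phosphoranes, which deliver the nucleophile to the secondary carbon or collapse to an epoxide. Tosylation then displacement costs one more step but is regiochemically unambiguous. The cut removes the whole heterocycle and leaves an acyclic chain.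

**14 to 11.** Tosylate **14** comes from triol **13** by primary-selective sulfonylation. Triol **13** comes from acetonide **12** by hydrolysis, and **12** from diol **11** by silylation of the secondary hydroxyl. These are changes of functional groups only. Their order is fixed: the C5' hydroxyl must be silylated before the acid step, and the dioxolane must be opened before C1' can be activated. The forward reactions must distinguish a secondary from a tertiary hydroxyl, and a terminal dioxolane from a secondary silyl ether.

**11 to 9.** The C5'–H bond is cut, giving β-hydroxy enone **9**. The free tertiary C3' hydroxyl is placed 1,3 to the ketone, so an internally delivered hydride (through borohydride **10**) can set C5' without a chiral reagent. The precursor has one stereocentre less. The forward reaction must give the 3',5'-anti diol.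

**9 to 4 and 7 (key disconnection).** The C3'–C4' bond is cut, giving methyl ketone **4** and silyloxydiene **7**; the forward reaction passes through aldolate **8**.
- A cut at C4'–C5' would need a β-alkoxy aldehyde prone to retro-aldol cleavage and offers no handle on C5'.
- A cut at C2'–C3' would abandon the glycerate carbon as the source of chirality.
- The chosen cut divides the chain into a four-carbon and a six-carbon piece, both from commodity chemicals, and creates C3' next to the only resident stereocentre.
- The forward reaction must attack the ketone in the non-chelated (polar Felkin–Anh) sense. A chelating Lewis acid such as TiCl4 would bridge the carbonyl and the α-oxygen and give the syn isomer. A monodentate boron Lewis acid and the poorly donating acetonide oxygen are therefore used.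

**4 to 1, and 7 to 5.** Ketone **4** is reached from ester **1** through Weinreb amide **2** (C–N, then C–C bond formation at the carboxyl carbon, via chelate **3**). Diene **7** is reached from mesityl oxide **5** by kinetic enolisation to dienolate **6** and O-silylation. Both are standard and leave the C2' stereocentre of **1** as the single source of chirality.

## Roads not taken

**Alternative 1:** The cut is the C3–C4 double bond of the pyranone ring. Acrylate A1, an aryl acrylate with an ortho vinyl group and the complete silylated epoxy side chain, would be cyclised by ring-closing metathesis with second-generation Hoveyda–Grubbs catalyst. The product A2 is the same compound as **20** and would be desilylated.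
- Merits: the conditions are neutral, and the lactone is created after all basic steps. In that one respect this road is gentler on the heterocycle than the chosen plan, which exposes the coumarin to K2CO3 in DMF and to NaH.
- Weak points: the metathesis builds a ring system that is purchasable as **15** and touches none of the three stereocentres. The whole stereochemical problem of the chain must still be solved before A1. The aromatic core of A1 needs formylation, olefination and acylation of a differentiated trioxygenated benzene. The catalyst must leave the C6'=C7' trisubstituted alkene alone at the temperatures an electron-poor acrylate needs, where cross-metathesis with loss of isobutene is a known leak. The aryl acrylate is itself labile to base and nucleophiles and can only be installed last.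
- Comparison: the chosen plan meets the lactone's sensitivity more cheaply, by introducing **15** late under anhydrous, non-nucleophilic bases, and spends its steps on the stereocentres.

**Alternative 2:** The cut is the C2'–C3' bond with both oxygens in place. Allene A4 would be hydroborated with diisopinocampheylborane, and the γ-alkoxy-γ-methylallylborane reagent formed in the flask would add to aryloxyacetaldehyde A3. The product is the anti diol monoether A5.
- Merits: C2' and C3' are set together under reagent control, independent of substrate bias. The two oxygens emerge differentiated (free C2' hydroxyl, protected C3' oxygen), which is what the epoxide closure needs. On both counts this is better than the chosen plan, whose C3' selectivity rests on a Felkin preference.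
- Weak points: the γ-carbon of the allylborane is fully substituted, and the anti outcome depends on a defined geometry that 1,3-boratropic shift can erode. Aldehyde A3 is an α-aryloxy aldehyde prone to hydration and oligomerisation, and the borinate must be worked up without alkaline peroxide to spare the lactone. After A5 the chain still ends at a vinyl group. C4'–C7' and the C5' stereocentre must then be built by hydroboration, oxidation to the aldehyde level and a stereoselective alkenyl addition. All of this would be done with the coumarin on board, and with C5' set by a second independent asymmetric step.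
- Comparison: the chosen plan installs the full carbon chain and the C5' oxygen in the key step, sets C5' by relay from C3', and keeps the heterocycle out until step 9.

**Alternative 3:** The cut is the pair of epoxide C–O bonds on the intact chain. Dienal A6 would be epoxidised with H2O2 and a diarylprolinol silyl ether catalyst to epoxy aldehyde A7. Reduction, Mitsunobu etherification with **15** and desilylation would follow.
- Merits: one catalytic, reagent-controlled step delivers both oxirane stereocentres with no diol detour, and the endgame is three steps. After its key step this road is shorter than the chosen one, and Mitsunobu etherification of a 2,3-epoxy alcohol is reliable.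
- Weak points: A6 is a β,β-disubstituted enal. Its iminium ion is hindered, and its γ-hydrogens (the C4' methylene and the C3' methyl) allow dienamine formation. E/Z scrambling by that path would appear as cis/trans epoxide mixtures. The resident C5' silyloxy centre may be matched or mismatched with the catalyst. A6 itself requires a separate asymmetric step for C5' and control of the alkene geometry.
- Comparison: the chosen plan accepts a longer endgame (diol to epoxide) and two substrate-controlled selections. In return all three stereocentres derive from one purchased stereocentre, and there is no alkene geometry to control.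

Key step: step 4

Assumption: 7-hydroxy-8-methoxycoumarin (**15**, daphnetin 8-methyl ether) and methyl (S)-2,2-dimethyl-1,3-dioxolane-4-carboxylate (**1**) are treated as purchasable building blocks.

## Route

Step 1
Reactants: 1 methyl (S)-2,2-dimethyl-1,3-dioxolane-4-carboxylate
Product: 2 (S)-N-methoxy-N,2,2-trimethyl-1,3-dioxolane-4-carboxamide
Conditions: MeNH(OMe)·HCl, i-PrMgCl, THF, −20 → 0 °C
Reagents that add atoms: N,O-dimethylhydroxylamine hydrochloride, CNOC.Cl
Why: Weinreb amide formation by aminolysis of the ester with the chloromagnesium amide of N,O-dimethylhydroxylamine generated in the flask; the cold, weakly enolising conditions leave the dioxolane stereocentre (the future C2') untouched.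

Step 2
Reactants: 2 (S)-N-methoxy-N,2,2-trimethyl-1,3-dioxolane-4-carboxamide
Product: 4 1-[(4S)-2,2-dimethyl-1,3-dioxolan-4-yl]ethan-1-one, via magnesium hemiaminal 3 (not isolated)
Conditions: MeMgBr, THF, −20 → 0 °C; aq. NH4Cl
Reagents that add atoms: methylmagnesium bromide, C[Mg]Br
Why: Weinreb ketone synthesis; the five-membered magnesium chelate 3 holds the tetrahedral stage until work-up, so only one methyl group adds. The ketone is volatile and base-sensitive at the α-carbon, so it is isolated cold and used at once.

Step 3
Reactants: 5 mesityl oxide (4-methylpent-3-en-2-one)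
Product: 7 trimethyl[(4-methylpenta-1,3-dien-2-yl)oxy]silane, via lithium dienolate 6 (not isolated)
Conditions: LiN(i-Pr)2, THF, −78 °C; Me3SiCl, −78 °C → rt
Reagents that add atoms: chlorotrimethylsilane, C[Si](C)(C)Cl
Why: Kinetic deprotonation of the enone at the α'-methyl group by the hindered amide base gives the cross-conjugated dienolate 6, which is silylated on oxygen; this is a known preparation of the 2-silyloxydiene.

Step 4
Reactants: 4 1-[(4S)-2,2-dimethyl-1,3-dioxolan-4-yl]ethan-1-one; 7 trimethyl[(4-methylpenta-1,3-dien-2-yl)oxy]silane
Product: 9 (6R)-6-[(4S)-2,2-dimethyl-1,3-dioxolan-4-yl]-6-hydroxy-2-methylhept-2-en-4-one, via difluoroboryl aldolate 8 (not isolated)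
Conditions: BF3·OEt2 (1.2 equiv), CH2Cl2, −78 °C; then aq. NaHCO3 at −78 °C
Reagents that add atoms: none
Why: Mukaiyama aldol addition to an α-alkoxy ketone through an open transition state: BF3 binds the ketone oxygen of 4 as a monodentate Lewis acid, the CH2 terminus of 7 (its only enol-ether carbon) attacks the activated carbonyl, and the silyloxocarbenium ion loses Me3SiF to leave aldolate 8, which aqueous NaHCO3 hydrolyses to 9. The closest known reaction type is the BF3-mediated addition of silyl enol ethers and ketene acetals to glyceraldehyde acetonide and to α-alkoxy ketones, which gives the anti adducts. No ring is closed. The one new stereocentre, C3', is set by the resident C2' centre under polar Felkin–Anh control: the C2'–O bond stands perpendicular to the carbonyl plane and anti to the incoming nucleophile, the C2'–H lies on the side of the ketone methyl group next to the line of attack, and the nucleophile should therefore enter the Re face and give the (3'R) carbinol with the C2' and C3' oxygens anti. The step needs non-chelation facial selectivity and an intact C2' centre; BF3 offers a single coordination site and the acetonide oxygen is a poor donor, which excludes the five-membered chelate that leads to the syn isomer, and the non-basic medium at −78 °C avoids enolisation toward C2'. Regiochemistry is not in question, and quenching cold prevents retro-aldol cleavage of the tertiary aldol.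

Step 5
Reactants: 9 (6R)-6-[(4S)-2,2-dimethyl-1,3-dioxolan-4-yl]-6-hydroxy-2-methylhept-2-en-4-one
Product: 11 (4R,6R)-6-[(4S)-2,2-dimethyl-1,3-dioxolan-4-yl]-2-methylhept-2-ene-4,6-diol, via alkoxydiacetoxyborohydride 10 (not isolated)
Conditions: Me4NBH(OAc)3, MeCN/AcOH (1:1), −35 → −20 °C; aq. NaHCO3
Reagents that add atoms: none
Why: Evans–Saksena reduction: the tertiary C3' hydroxyl exchanges an acetate on boron to give 10, which delivers hydride internally to the acid-activated enone carbonyl (1,2-reduction) through a chair with the dioxolanyl group equatorial and the C3' methyl axial. This should give the 3',5'-anti diol, that is (5'R); the reagent leaves the conjugated double bond alone, and the acetonide tolerates cold acetic acid.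

Step 6
Reactants: 11 (4R,6R)-6-[(4S)-2,2-dimethyl-1,3-dioxolan-4-yl]-2-methylhept-2-ene-4,6-diol
Product: 12 (2R,4R)-4-[(tert-butyldimethylsilyl)oxy]-2-[(4S)-2,2-dimethyl-1,3-dioxolan-4-yl]-6-methylhept-5-en-2-ol
Conditions: t-BuMe2SiCl, imidazole, DMF, 0 °C → rt
Reagents that add atoms: tert-butyldimethylsilyl chloride, CC(C)(C)[Si](C)(C)Cl
Why: Silylation of the secondary allylic alcohol; the tertiary C3' hydroxyl does not react with the silyl chloride under imidazole catalysis, so the two hydroxyls are distinguished by their substitution alone.

Step 7
Reactants: 12 (2R,4R)-4-[(tert-butyldimethylsilyl)oxy]-2-[(4S)-2,2-dimethyl-1,3-dioxolan-4-yl]-6-methylhept-5-en-2-ol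
Product: 13 (2S,3R,5R)-5-[(tert-butyldimethylsilyl)oxy]-3,7-dimethyloct-6-ene-1,2,3-triol
Conditions: AcOH/H2O (4:1), rt
Reagents that add atoms: none
Why: Acid hydrolysis of a terminal isopropylidene acetal; a secondary tert-butyldimethylsilyl ether and the tertiary alcohol are expected to persist in aqueous acetic acid at room temperature, and the medium is too weakly acidic to ionise the allylic C5'–O bond. The reaction is followed and stopped at full conversion.

Step 8
Reactants: 13 (2S,3R,5R)-5-[(tert-butyldimethylsilyl)oxy]-3,7-dimethyloct-6-ene-1,2,3-triol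
Product: 14 (2S,3R,5R)-5-[(tert-butyldimethylsilyl)oxy]-2,3-dihydroxy-3,7-dimethyloct-6-en-1-yl 4-methylbenzenesulfonate
Conditions: TsCl, Bu2SnO (2 mol%), Et3N, CH2Cl2, 0 °C → rt
Reagents that add atoms: 4-methylbenzenesulfonyl chloride, Cc1ccc(cc1)S(Cl)(=O)=O
Why: Bu2SnO-catalysed regioselective sulfonylation of a terminal 1,2-diol: the primary oxygen is tosylated, while the secondary and tertiary hydroxyls stay free.

Step 9
Reactants: 14 (2S,3R,5R)-5-[(tert-butyldimethylsilyl)oxy]-2,3-dihydroxy-3,7-dimethyloct-6-en-1-yl 4-methylbenzenesulfonate; 15 7-hydroxy-8-methoxy-2H-chromen-2-one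
Product: 17 7-{[(2S,3R,5R)-5-[(tert-butyldimethylsilyl)oxy]-2,3-dihydroxy-3,7-dimethyloct-6-en-1-yl]oxy}-8-methoxy-2H-chromen-2-one, via potassium phenoxide 16 (not isolated)
Conditions: K2CO3, DMF, 60 °C
Reagents that add atoms: none
Why: Williamson ether synthesis: carbonate deprotonates the acidic 7-hydroxyl of 15 and phenoxide 16 displaces the primary sulfonate by SN2. A competing closure of the C2' hydroxyl onto C1' would be reopened by the phenoxide at the same primary carbon, so both paths converge on 17 with C2' unchanged; the lactone is stable to anhydrous carbonate in DMF.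

Step 10
Reactants: 17 7-{[(2S,3R,5R)-5-[(tert-butyldimethylsilyl)oxy]-2,3-dihydroxy-3,7-dimethyloct-6-en-1-yl]oxy}-8-methoxy-2H-chromen-2-one
Product: 18 (2S,3R,5R)-5-[(tert-butyldimethylsilyl)oxy]-3-hydroxy-1-[(8-methoxy-2-oxo-2H-chromen-7-yl)oxy]-3,7-dimethyloct-6-en-2-yl methanesulfonate
Conditions: MsCl (1.2 equiv), Et3N, CH2Cl2, −10 °C
Reagents that add atoms: methanesulfonyl chloride, CS(Cl)(=O)=O
Why: Sulfonylation of the only secondary hydroxyl; the tertiary C3' hydroxyl is too hindered to react at −10 °C with a slight excess of reagent, and C2' keeps its configuration in the mesylate.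

Step 11
Reactants: 18 (2S,3R,5R)-5-[(tert-butyldimethylsilyl)oxy]-3-hydroxy-1-[(8-methoxy-2-oxo-2H-chromen-7-yl)oxy]-3,7-dimethyloct-6-en-2-yl methanesulfonate
Product: 20 7-({(2R,3R)-3-[(2R)-2-[(tert-butyldimethylsilyl)oxy]-4-methylpent-3-en-1-yl]-3-methyloxiran-2-yl}methoxy)-8-methoxy-2H-chromen-2-one, via sodium alkoxide 19 (not isolated)
Conditions: NaH, THF, 0 °C → rt
Reagents that add atoms: none
Why: Intramolecular Williamson reaction (3-exo-tet): the tertiary alkoxide 19 displaces the C2' mesylate from the back, inverting C2' from S to R while C3' keeps its oxygen and configuration, so the anti diol becomes the trans (2'R,3'R) epoxide. NaH is not nucleophilic toward the lactone.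

Step 12
Reactants: 20 7-({(2R,3R)-3-[(2R)-2-[(tert-butyldimethylsilyl)oxy]-4-methylpent-3-en-1-yl]-3-methyloxiran-2-yl}methoxy)-8-methoxy-2H-chromen-2-one
Product: 21 7-({(2R,3R)-3-[(2R)-2-hydroxy-4-methylpent-3-en-1-yl]-3-methyloxiran-2-yl}methoxy)-8-methoxy-2H-chromen-2-one
Conditions: Bu4NF, AcOH, THF, 0 °C → rt
Reagents that add atoms: none
Why: Fluoride-induced desilylation, buffered with acetic acid so that neither the lactone nor the epoxide meets free alkoxide or hydroxide; no stereocentre is touched and no acid strong enough to open the epoxide is present.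

## Compound list

1 | methyl (S)-2,2-dimethyl-1,3-dioxolane-4-carboxylate | COC(=O)[C@@H]1COC(C)(C)O1 | starting material
2 | (S)-N-methoxy-N,2,2-trimethyl-1,3-dioxolane-4-carboxamide | CON(C)C(=O)[C@@H]1COC(C)(C)O1 | intermediate
3 | bromomagnesium 1-[(4S)-2,2-dimethyl-1,3-dioxolan-4-yl]-1-[methoxy(methyl)amino]ethan-1-olate (hemiaminal carbon undefined; not isolated) | CON(C)C(C)(O[Mg]Br)[C@@H]1COC(C)(C)O1 | intermediate
4 | 1-[(4S)-2,2-dimethyl-1,3-dioxolan-4-yl]ethan-1-one | CC(=O)[C@@H]1COC(C)(C)O1 | intermediate
5 | mesityl oxide (4-methylpent-3-en-2-one) | CC(C)=CC(C)=O | starting material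
6 | lithium 4-methylpenta-1,3-dien-2-olate (not isolated) | [Li]OC(=C)C=C(C)C | intermediate
7 | trimethyl[(4-methylpenta-1,3-dien-2-yl)oxy]silane | CC(C)=CC(=C)O[Si](C)(C)C | intermediate
8 | difluoro{[(2R)-2-[(4S)-2,2-dimethyl-1,3-dioxolan-4-yl]-6-methyl-4-oxohept-5-en-2-yl]oxy}borane (not isolated) | CC(C)=CC(=O)C[C@@](C)(OB(F)F)[C@@H]1COC(C)(C)O1 | intermediate
9 | (6R)-6-[(4S)-2,2-dimethyl-1,3-dioxolan-4-yl]-6-hydroxy-2-methylhept-2-en-4-one | CC(C)=CC(=O)C[C@@](C)(O)[C@@H]1COC(C)(C)O1 | intermediate
10 | tetramethylammonium diacetoxy(hydrido){[(2R)-2-[(4S)-2,2-dimethyl-1,3-dioxolan-4-yl]-6-methyl-4-oxohept-5-en-2-yl]oxy}borate (not isolated) | CC(C)=CC(=O)C[C@@](C)(O[BH-](OC(C)=O)OC(C)=O)[C@@H]1COC(C)(C)O1.C[N+](C)(C)C | intermediate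
11 | (4R,6R)-6-[(4S)-2,2-dimethyl-1,3-dioxolan-4-yl]-2-methylhept-2-ene-4,6-diol | CC(C)=C[C@H](O)C[C@@](C)(O)[C@@H]1COC(C)(C)O1 | intermediate
12 | (2R,4R)-4-[(tert-butyldimethylsilyl)oxy]-2-[(4S)-2,2-dimethyl-1,3-dioxolan-4-yl]-6-methylhept-5-en-2-ol | CC(C)=C[C@H](O[Si](C)(C)C(C)(C)C)C[C@@](C)(O)[C@@H]1COC(C)(C)O1 | intermediate
13 | (2S,3R,5R)-5-[(tert-butyldimethylsilyl)oxy]-3,7-dimethyloct-6-ene-1,2,3-triol | CC(C)=C[C@H](O[Si](C)(C)C(C)(C)C)C[C@@](C)(O)[C@@H](O)CO | intermediate
14 | (2S,3R,5R)-5-[(tert-butyldimethylsilyl)oxy]-2,3-dihydroxy-3,7-dimethyloct-6-en-1-yl 4-methylbenzenesulfonate | CC(C)=C[C@H](O[Si](C)(C)C(C)(C)C)C[C@@](C)(O)[C@@H](O)COS(=O)(=O)c1ccc(C)cc1 | intermediate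
15 | 7-hydroxy-8-methoxy-2H-chromen-2-one (7-hydroxy-8-methoxycoumarin) | COc1c(O)ccc2ccc(=O)oc12 | starting material
16 | potassium 8-methoxy-2-oxo-2H-chromen-7-olate (not isolated) | COc1c([O-])ccc2ccc(=O)oc12.[K+] | intermediate
17 | 7-{[(2S,3R,5R)-5-[(tert-butyldimethylsilyl)oxy]-2,3-dihydroxy-3,7-dimethyloct-6-en-1-yl]oxy}-8-methoxy-2H-chromen-2-one | CC(C)=C[C@H](O[Si](C)(C)C(C)(C)C)C[C@@](C)(O)[C@@H](O)COc1ccc2ccc(=O)oc2c1OC | intermediate
18 | (2S,3R,5R)-5-[(tert-butyldimethylsilyl)oxy]-3-hydroxy-1-[(8-methoxy-2-oxo-2H-chromen-7-yl)oxy]-3,7-dimethyloct-6-en-2-yl methanesulfonate | CC(C)=C[C@H](O[Si](C)(C)C(C)(C)C)C[C@@](C)(O)[C@@H](OS(C)(=O)=O)COc1ccc2ccc(=O)oc2c1OC | intermediate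
19 | sodium (2S,3R,5R)-5-[(tert-butyldimethylsilyl)oxy]-2-[(methanesulfonyl)oxy]-1-[(8-methoxy-2-oxo-2H-chromen-7-yl)oxy]-3,7-dimethyloct-6-en-3-olate (not isolated) | CC(C)=C[C@H](O[Si](C)(C)C(C)(C)C)C[C@@](C)([O-])[C@@H](OS(C)(=O)=O)COc1ccc2ccc(=O)oc2c1OC.[Na+] | intermediate
20 | 7-({(2R,3R)-3-[(2R)-2-[(tert-butyldimethylsilyl)oxy]-4-methylpent-3-en-1-yl]-3-methyloxiran-2-yl}methoxy)-8-methoxy-2H-chromen-2-one | COc1c(OC[C@H]2O[C@]2(C)C[C@@H](O[Si](C)(C)C(C)(C)C)C=C(C)C)ccc2ccc(=O)oc12 | intermediate
21 | 7-({(2R,3R)-3-[(2R)-2-hydroxy-4-methylpent-3-en-1-yl]-3-methyloxiran-2-yl}methoxy)-8-methoxy-2H-chromen-2-one | COc1c(OC[C@H]2O[C@]2(C)C[C@@H](O)C=C(C)C)ccc2ccc(=O)oc12 | target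

## Step count and least certain steps

Total: 12 steps. Longest linear sequence: 11 steps (steps 1, 2 and 4 to 12, from ester 1). Step 3 is a one-step side branch from mesityl oxide.

**Step 4 (key step).** The most likely failure is poor facial selectivity at the ketone. A ketone acceptor is less electrophilic than an aldehyde, and the Felkin bias rests only on the difference between the C2' substituents next to a methyl ketone. Slow addition would also give time for retro-aldol cleavage, for closure of the tertiary hydroxyl onto the enone, or for opening of the dioxolane by the Lewis acid.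

The fallback sets C3' under reagent control and reaches 9 by another bond sequence. It starts from ketone 4.
- Allylboration with the enantiomer of B-allyl-10-phenyl-9-borabicyclo[3.3.2]decane that is matched with the Felkin preference (Et2O, −78 °C, amino alcohol work-up) would give (2R)-2-[(4S)-2,2-dimethyl-1,3-dioxolan-4-yl]pent-4-en-2-ol F1.
- Ozonolysis (O3, CH2Cl2, −78 °C; PPh3) would give (3R)-3-[(4S)-2,2-dimethyl-1,3-dioxolan-4-yl]-3-hydroxybutanal F2.
- Addition of Me2C=CHMgBr (THF, −78 → 0 °C) would give (6R)-6-[(4S)-2,2-dimethyl-1,3-dioxolan-4-yl]-2-methylhept-2-ene-4,6-diol F3 as a mixture at C4.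
- MnO2 in CH2Cl2 would oxidise only the allylic carbinol and return to the route at enone 9.

**Step 5.** The most likely failure is low 1,3-anti selectivity. The tertiary carbinol offers a methyl and a dioxolanyl group for the axial position of the chair. Acetate exchange at a tertiary hydroxyl may also be slow enough for undirected reduction to compete.

The fallback replaces internal delivery by catalyst control. It starts from 9.
- Silylation with N-(trimethylsilyl)imidazole would give (6R)-6-[(4S)-2,2-dimethyl-1,3-dioxolan-4-yl]-2-methyl-6-[(trimethylsilyl)oxy]hept-2-en-4-one F4.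
- CBS reduction with (S)-2-methyl-CBS-oxazaborolidine and catecholborane (toluene, −78 °C), the alkenyl group acting as the large substituent, would give (4R,6R)-6-[(4S)-2,2-dimethyl-1,3-dioxolan-4-yl]-2-methyl-6-[(trimethylsilyl)oxy]hept-2-en-4-ol F5.
- t-BuMe2SiCl and imidazole would give (4R,6R)-4-[(tert-butyldimethylsilyl)oxy]-6-[(4S)-2,2-dimethyl-1,3-dioxolan-4-yl]-2-methyl-6-[(trimethylsilyl)oxy]hept-2-ene F6.
- K2CO3 in MeOH at 0 °C would remove only the trimethylsilyl group and return to the route at 12.

**Step 9.** The most likely failure is loss of material along a side path. The C2' hydroxyl can close onto C1', and the oxirane can then migrate toward C3' (Payne-type shift) and stall as an internal epoxide. Slow alkylation would also leave time for base-induced silyl migration.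

The fallback attaches the coumarin by Mitsunobu etherification of an epoxy alcohol. It starts from triol 13.
- Primary-selective acetylation (AcCl, 2,4,6-collidine, CH2Cl2, −78 °C) would give (2S,3R,5R)-5-[(tert-butyldimethylsilyl)oxy]-2,3-dihydroxy-3,7-dimethyloct-6-en-1-yl acetate F7.
- MsCl and Et3N would give (2S,3R,5R)-5-[(tert-butyldimethylsilyl)oxy]-3-hydroxy-2-[(methanesulfonyl)oxy]-3,7-dimethyloct-6-en-1-yl acetate F8.
- NaH in THF would close the oxirane with inversion at C2' to {(2R,3R)-3-[(2R)-2-[(tert-butyldimethylsilyl)oxy]-4-methylpent-3-en-1-yl]-3-methyloxiran-2-yl}methyl acetate F9. The acetate stays on until the ring is closed, so the C1' oxygen cannot compete for the sulfonate.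
- K2CO3 in MeOH at 0 °C would give {(2R,3R)-3-[(2R)-2-[(tert-butyldimethylsilyl)oxy]-4-methylpent-3-en-1-yl]-3-methyloxiran-2-yl}methanol F10.
- Mitsunobu reaction of F10 with phenol 15 (PPh3, diisopropyl azodicarboxylate, THF, 0 °C → rt) would return to the route at 20.

**Step 10 (with the closure in step 11).** The most likely failure is incomplete discrimination between the hindered secondary C2' hydroxyl and the tertiary one during sulfonylation. In the closure, the strong base could also move the silyl group from O5' to the C3' alkoxide.

The fallback is a one-step Mitsunobu cyclodehydration. It starts from diol 17, with PPh3 and diisopropyl azodicarboxylate in toluene. The secondary oxygen is activated as the alkoxyphosphonium ion and the tertiary hydroxyl displaces it with the same inversion at C2'. It returns to the route at 20 without a sulfonate and without a strong base.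

## Further compounds

F1 | step 4 | (2R)-2-[(4S)-2,2-dimethyl-1,3-dioxolan-4-yl]pent-4-en-2-ol | C=CC[C@@](C)(O)[C@@H]1COC(C)(C)O1
F2 | step 4 | (3R)-3-[(4S)-2,2-dimethyl-1,3-dioxolan-4-yl]-3-hydroxybutanal | O=CC[C@@](C)(O)[C@@H]1COC(C)(C)O1
F3 | step 4 | (6R)-6-[(4S)-2,2-dimethyl-1,3-dioxolan-4-yl]-2-methylhept-2-ene-4,6-diol (mixture at C4) | CC(C)=CC(O)C[C@@](C)(O)[C@@H]1COC(C)(C)O1
F4 | step 5 | (6R)-6-[(4S)-2,2-dimethyl-1,3-dioxolan-4-yl]-2-methyl-6-[(trimethylsilyl)oxy]hept-2-en-4-one | CC(C)=CC(=O)C[C@@](C)(O[Si](C)(C)C)[C@@H]1COC(C)(C)O1
F5 | step 5 | (4R,6R)-6-[(4S)-2,2-dimethyl-1,3-dioxolan-4-yl]-2-methyl-6-[(trimethylsilyl)oxy]hept-2-en-4-ol | CC(C)=C[C@H](O)C[C@@](C)(O[Si](C)(C)C)[C@@H]1COC(C)(C)O1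
F6 | step 5 | (4R,6R)-4-[(tert-butyldimethylsilyl)oxy]-6-[(4S)-2,2-dimethyl-1,3-dioxolan-4-yl]-2-methyl-6-[(trimethylsilyl)oxy]hept-2-ene | CC(C)=C[C@H](O[Si](C)(C)C(C)(C)C)C[C@@](C)(O[Si](C)(C)C)[C@@H]1COC(C)(C)O1
F7 | step 9 | (2S,3R,5R)-5-[(tert-butyldimethylsilyl)oxy]-2,3-dihydroxy-3,7-dimethyloct-6-en-1-yl acetate | CC(C)=C[C@H](O[Si](C)(C)C(C)(C)C)C[C@@](C)(O)[C@@H](O)COC(C)=O
F8 | step 9 | (2S,3R,5R)-5-[(tert-butyldimethylsilyl)oxy]-3-hydroxy-2-[(methanesulfonyl)oxy]-3,7-dimethyloct-6-en-1-yl acetate | CC(C)=C[C@H](O[Si](C)(C)C(C)(C)C)C[C@@](C)(O)[C@@H](OS(C)(=O)=O)COC(C)=O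
F9 | step 9 | {(2R,3R)-3-[(2R)-2-[(tert-butyldimethylsilyl)oxy]-4-methylpent-3-en-1-yl]-3-methyloxiran-2-yl}methyl acetate | CC(=O)OC[C@H]1O[C@]1(C)C[C@@H](O[Si](C)(C)C(C)(C)C)C=C(C)C
F10 | step 9 | {(2R,3R)-3-[(2R)-2-[(tert-butyldimethylsilyl)oxy]-4-methylpent-3-en-1-yl]-3-methyloxiran-2-yl}methanol | OC[C@H]1O[C@]1(C)C[C@@H](O[Si](C)(C)C(C)(C)C)C=C(C)C
F0 | step 10 | none | none
A1 | alternative 1 | 2-ethenyl-6-methoxy-5-({(2R,3R)-3-[(2R)-2-[(tert-butyldimethylsilyl)oxy]-4-methylpent-3-en-1-yl]-3-methyloxiran-2-yl}methoxy)phenyl prop-2-enoate | C=CC(=O)Oc1c(C=C)ccc(OC[C@H]2O[C@]2(C)C[C@@H](O[Si](C)(C)C(C)(C)C)C=C(C)C)c1OC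
A2 | alternative 1 | 7-({(2R,3R)-3-[(2R)-2-[(tert-butyldimethylsilyl)oxy]-4-methylpent-3-en-1-yl]-3-methyloxiran-2-yl}methoxy)-8-methoxy-2H-chromen-2-one | COc1c(OC[C@H]2O[C@]2(C)C[C@@H](O[Si](C)(C)C(C)(C)C)C=C(C)C)ccc2ccc(=O)oc12
A3 | alternative 2 | 2-[(8-methoxy-2-oxo-2H-chromen-7-yl)oxy]acetaldehyde | COc1c(OCC=O)ccc2ccc(=O)oc12
A4 | alternative 2 | 1-[(buta-2,3-dien-2-yloxy)methyl]-4-methoxybenzene | C=C=C(C)OCc1ccc(OC)cc1
A5 | alternative 2 | 7-{[(2S,3R)-2-hydroxy-3-[(4-methoxybenzyl)oxy]-3-methylpent-4-en-1-yl]oxy}-8-methoxy-2H-chromen-2-one | COc1c(OC[C@H](O)[C@](C)(OCc3ccc(OC)cc3)C=C)ccc2ccc(=O)oc12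
A6 | alternative 3 | (2E,5R)-5-[(tert-butyldimethylsilyl)oxy]-3,7-dimethylocta-2,6-dienal | O=C/C=C(\C)C[C@@H](O[Si](C)(C)C(C)(C)C)C=C(C)C
A7 | alternative 3 | (2S,3R)-3-[(2R)-2-[(tert-butyldimethylsilyl)oxy]-4-methylpent-3-en-1-yl]-3-methyloxirane-2-carbaldehyde | O=C[C@H]1O[C@]1(C)C[C@@H](O[Si](C)(C)C(C)(C)C)C=C(C)C
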